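**Plan**

- Numbering: ring A (4-hydroxy-3,5-dimethoxyphenyl) sits on carbinol carbon C7; C8 carries the C9 methyl and the ether oxygen O4' of ring B (2,6-dimethoxy-4-propenylphenyl).
- Cuts: first the ring B–propenyl bond (aryl bromide plus an (E)-propenylboronate), then the C9 methyl is traced back to an ester carbon, then C8–O4' and C7–C8 are cut together, leaving 4-bromo-2,6-dimethoxyphenol, ethyl diazoacetate and O-silylated syringaldehyde.
- Enabling feature: C8 is bonded simultaneously to O4' of ring B, to the ring A carbinol carbon C7 and to the one-carbon unit C9. This is the substitution pattern produced when a carbene carbon inserts into a phenol O–H bond and the ylide is intercepted by an aldehyde; no ring has to be formed.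
- Forward order: silylation of syringaldehyde; three-component union (both chain bonds at once); ester to CH2OH to CH2OTs to CH3; Suzuki coupling for the E-propenyl group; desilylation.
- Stereochemistry: C7 and C8 (anti) are both set in the three-component step by a chiral Zr(OtBu)4/BINOL Lewis acid that holds the aldehyde. The E alkene comes from a stereodefined boronate.

Key step: step 2

Assumption: the sense of induction of the Zr(OtBu)4/BINOL complex cannot be predicted for this substrate pairing; whichever BINOL enantiomer leads to the (2R,3R) ester in a pilot run would be used.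

**Step 1**
Reactants: 1 syringaldehyde (4-hydroxy-3,5-dimethoxybenzaldehyde)
Product: 2 3,5-dimethoxy-4-(triisopropylsilyloxy)benzaldehyde
Conditions: TIPSCl, imidazole, DMF, rt
Reagents that add atoms: chlorotri(propan-2-yl)silane (TIPSCl), CC(C)[Si](Cl)(C(C)C)C(C)C
Why: Silylation of a phenol with a silyl chloride and imidazole is routine even for a hydroxyl flanked by two methoxy groups, and the triisopropylsilyl ether is chosen because it should outlast the hydride reagents and the aqueous carbonate of the later steps while remaining removable with fluoride; no stereocentre is involved.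

**Step 2**
Reactants: 2 3,5-dimethoxy-4-(triisopropylsilyloxy)benzaldehyde; 3 4-bromo-2,6-dimethoxyphenol; 4 ethyl diazoacetate
Product: 6 anti-configured ethyl (2R,3R)-2-(4-bromo-2,6-dimethoxyphenoxy)-3-hydroxy-3-[3,5-dimethoxy-4-(triisopropylsilyloxy)phenyl]propanoate, via oxonium ylide 5 (not isolated)
Conditions: Rh2(OAc)4 (2 mol %), Zr(OtBu)4 (15 mol %) + BINOL (30 mol %, the enantiomer that gives 6) (premixed, tBuOH removed in vacuo), 4 Å MS, CH2Cl2, 0 °C, 4 added slowly by syringe pump to 3 and excess 2
Reagents that add atoms: none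
Why: Proposed new method: Rh2(OAc)4 should strip nitrogen from 4 to give an electrophilic carbene bound to Rh2(OAc)4, the hydroxyl oxygen of phenol 3 should add to it to give the protic oxonium ylide 5 (in equilibrium with its enol form), and this nucleophile should add to the carbonyl carbon of aldehyde 2, activated on the chiral complex formed from Zr(OtBu)4 and BINOL, before the 1,2-proton shift that would end in the simple aryloxyacetate, so that C8–O4' and C7–C8 are made in one operation. The closest known reaction type is the three-component coupling of aryl diazoacetates with alcohols and aldehydes or imines under Rh2(OAc)4 and a chiral Lewis or Brønsted acid co-catalyst; an acceptor-only diazoacetate combined with a phenol and an aryl aldehyde under stereocontrol is the untested extension. No ring is closed. Both new stereocentres arise in the aldol-type C–C bond formation: the BINOL-bearing tetravalent zirconium centre that holds the aldehyde should shield one carbonyl face (C7, 3R in the ester) and, in a compact transition state in which the aryloxy group of the enol and the aryl group of the aldehyde avoid each other, select the enol face (C8, 2R), which corresponds to the anti adduct. Chemoselectivity rests on the substrates: ring B has both ortho positions and the para position blocked and carries bromine in place of the propenyl group, so O–H insertion is the only open path for the carbene (no cyclopropanation, no attack on ring C–H bonds), while the aldehyde cannot enolise and its 4-silyloxy group is twisted out of conjugation by the two flanking methoxy groups, so the carbonyl should be about as electrophilic as that of benzaldehyde. Slow addition of 4, excess aldehyde and removal of tBuOH from the Lewis acid should favour interception of 5 over the proton shift, carbene dimerisation and direct addition of 4 to the aldehyde.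

**Step 3**
Reactants: 6 ethyl (2R,3R)-2-(4-bromo-2,6-dimethoxyphenoxy)-3-hydroxy-3-[3,5-dimethoxy-4-(triisopropylsilyloxy)phenyl]propanoate
Product: 7 (1R,2S)-2-(4-bromo-2,6-dimethoxyphenoxy)-1-[3,5-dimethoxy-4-(triisopropylsilyloxy)phenyl]propane-1,3-diol
Conditions: LiBH4, THF, 0 °C to rt; aq. NH4Cl
Reagents that add atoms: none
Why: Chemoselective borohydride reduction of an ester to the primary alcohol is the standard conversion of 2-aryloxy-3-hydroxy esters into 1,3-diols; LiBH4 is not basic enough to epimerise C8 or to start a retro-aldol cleavage and leaves the aryl bromide and silyl ether untouched, so both stereocentres are carried over (C8 is now named S only because the substituent ranking changes).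

**Step 4**
Reactants: 7 (1R,2S)-2-(4-bromo-2,6-dimethoxyphenoxy)-1-[3,5-dimethoxy-4-(triisopropylsilyloxy)phenyl]propane-1,3-diol
Product: 8 (2S,3R)-2-(4-bromo-2,6-dimethoxyphenoxy)-3-hydroxy-3-[3,5-dimethoxy-4-(triisopropylsilyloxy)phenyl]propyl 4-methylbenzenesulfonate
Conditions: TsCl (1.1 equiv), pyridine, CH2Cl2, 0 °C
Reagents that add atoms: p-toluenesulfonyl chloride (TsCl), Cc1ccc(cc1)S(Cl)(=O)=O
Why: Selective sulfonylation of a primary hydroxyl in the presence of a hindered secondary benzylic one with a slight excess of TsCl at low temperature is routine, and no stereocentre is touched.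

**Step 5**
Reactants: 8 (2S,3R)-2-(4-bromo-2,6-dimethoxyphenoxy)-3-hydroxy-3-[3,5-dimethoxy-4-(triisopropylsilyloxy)phenyl]propyl 4-methylbenzenesulfonate
Product: 9 (1R,2S)-2-(4-bromo-2,6-dimethoxyphenoxy)-1-[3,5-dimethoxy-4-(triisopropylsilyloxy)phenyl]propan-1-ol
Conditions: LiEt3BH (3 equiv), THF, 0 °C to rt; aq. NH4Cl
Reagents that add atoms: none
Why: SN2 displacement of a primary tosylate by the strongly nucleophilic hydride LiEt3BH (hydride reduction of a sulfonate, as used for monotosylates of 1,3-diols) turns CH2OTs into the C9 methyl; the C7 hydroxyl is only deprotonated, the aryl bromide is inert to the reagent, and neither stereocentre takes part.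

**Step 6**
Reactants: 9 (1R,2S)-2-(4-bromo-2,6-dimethoxyphenoxy)-1-[3,5-dimethoxy-4-(triisopropylsilyloxy)phenyl]propan-1-ol
Product: 10 (1R,2S)-2-[2,6-dimethoxy-4-[(E)-prop-1-enyl]phenoxy]-1-[3,5-dimethoxy-4-(triisopropylsilyloxy)phenyl]propan-1-ol
Conditions: (E)-prop-1-enylboronic acid pinacol ester, PdCl2(dppf) (5 mol %), K2CO3, 1,4-dioxane/H2O, 80 °C, degassed
Reagents that add atoms: (E)-prop-1-enylboronic acid pinacol ester, C/C=C/B1OC(C)(C)C(C)(C)O1
Why: Suzuki–Miyaura coupling of an aryl bromide with an alkenylboronate proceeds with retention of the E geometry; the bromine lies between two unsubstituted ring positions, so oxidative addition to zerovalent palladium is unhindered, the boronic ester is preferred to a trifluoroborate so that no fluoride reaches the aryl silyl ether, and the carbinol stereocentres are remote from the reacting site.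

**Step 7**
Reactants: 10 (1R,2S)-2-[2,6-dimethoxy-4-[(E)-prop-1-enyl]phenoxy]-1-[3,5-dimethoxy-4-(triisopropylsilyloxy)phenyl]propan-1-ol
Product: 11 4-[(1R,2S)-2-[2,6-dimethoxy-4-[(E)-prop-1-enyl]phenoxy]-1-hydroxypropyl]-2,6-dimethoxyphenol (the target, 7R,8S in the C7/C8 numbering)
Conditions: Bu4NF, AcOH, THF, 0 °C
Reagents that add atoms: none
Why: Fluoride-induced cleavage of an aryl silyl ether (desilylation) is fast at 0 °C, and buffering with acetic acid should keep the liberated 4-hydroxybenzyl alcohol from forming a quinone methide under basic conditions, so C7, C8 and the propenyl group stay as they are.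

**Compound list**

1 | syringaldehyde (4-hydroxy-3,5-dimethoxybenzaldehyde) | COc1cc(C=O)cc(OC)c1O | starting material
2 | 3,5-dimethoxy-4-(triisopropylsilyloxy)benzaldehyde | COc1cc(C=O)cc(OC)c1O[Si](C(C)C)(C(C)C)C(C)C | intermediate
3 | 4-bromo-2,6-dimethoxyphenol | COc1cc(Br)cc(OC)c1O | starting material
4 | ethyl diazoacetate | CCOC(=O)C=[N+]=[N-] | starting material
5 | protic oxonium ylide from the O–H attack of 3 on the carbene of 4 (not isolated) | CCOC(=O)[CH-][OH+]c1c(OC)cc(Br)cc1OC | intermediate
6 | ethyl (2R,3R)-2-(4-bromo-2,6-dimethoxyphenoxy)-3-hydroxy-3-[3,5-dimethoxy-4-(triisopropylsilyloxy)phenyl]propanoate (anti) | COc1cc(Br)cc(OC)c1O[C@@H](C(=O)OCC)[C@H](O)c1cc(OC)c(O[Si](C(C)C)(C(C)C)C(C)C)c(OC)c1 | intermediate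
7 | (1R,2S)-2-(4-bromo-2,6-dimethoxyphenoxy)-1-[3,5-dimethoxy-4-(triisopropylsilyloxy)phenyl]propane-1,3-diol | COc1cc(Br)cc(OC)c1O[C@@H](CO)[C@H](O)c1cc(OC)c(O[Si](C(C)C)(C(C)C)C(C)C)c(OC)c1 | intermediate
8 | (2S,3R)-2-(4-bromo-2,6-dimethoxyphenoxy)-3-hydroxy-3-[3,5-dimethoxy-4-(triisopropylsilyloxy)phenyl]propyl 4-methylbenzenesulfonate | COc1cc(Br)cc(OC)c1O[C@@H](COS(=O)(=O)c1ccc(C)cc1)[C@H](O)c1cc(OC)c(O[Si](C(C)C)(C(C)C)C(C)C)c(OC)c1 | intermediate
9 | (1R,2S)-2-(4-bromo-2,6-dimethoxyphenoxy)-1-[3,5-dimethoxy-4-(triisopropylsilyloxy)phenyl]propan-1-ol | COc1cc(Br)cc(OC)c1O[C@@H](C)[C@H](O)c1cc(OC)c(O[Si](C(C)C)(C(C)C)C(C)C)c(OC)c1 | intermediate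
10 | (1R,2S)-2-[2,6-dimethoxy-4-[(E)-prop-1-enyl]phenoxy]-1-[3,5-dimethoxy-4-(triisopropylsilyloxy)phenyl]propan-1-ol | C/C=C/c1cc(OC)c(O[C@@H](C)[C@H](O)c2cc(OC)c(O[Si](C(C)C)(C(C)C)C(C)C)c(OC)c2)c(OC)c1 | intermediate
11 | 4-[(1R,2S)-2-[2,6-dimethoxy-4-[(E)-prop-1-enyl]phenoxy]-1-hydroxypropyl]-2,6-dimethoxyphenol | C/C=C/c1cc(OC)c(O[C@@H](C)[C@H](O)c2cc(OC)c(O)c(OC)c2)c(OC)c1 | target

**Step count**

Total: 7 steps. Longest linear sequence: 7 steps (1 → 2 → 6 → 7 → 8 → 9 → 10 → 11).

**Steps most likely to fail**

Step 2 (three-component union). The protic ylide may collapse by 1,2-proton shift before it is intercepted, giving only O–H insertion, or the aldol event may show poor facial and anti/syn selectivity with this unstabilised ylide. The fallback uses known chemistry in a different bond order; it sets out from phenol 3 and returns to the route at 9.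
- Mitsunobu etherification of 3 with ethyl (R)-lactate (PPh3, DIAD, THF, inversion at carbon) should give ethyl (S)-2-(4-bromo-2,6-dimethoxyphenoxy)propanoate F1, which already holds C8 with its methyl.
- Treatment with Me(MeO)NH·HCl and iPrMgCl in THF at −20 °C would convert it into the Weinreb amide (S)-2-(4-bromo-2,6-dimethoxyphenoxy)-N-methoxy-N-methylpropanamide F2.
- A second portion of 3 would be silylated (TIPSCl, imidazole, DMF) to (4-bromo-2,6-dimethoxyphenoxy)triisopropylsilane F3 and converted with Mg in THF into [3,5-dimethoxy-4-(triisopropylsilyloxy)phenyl]magnesium bromide F4.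
- Addition of F4 to F2 at low temperature would give the ketone (S)-2-(4-bromo-2,6-dimethoxyphenoxy)-1-[3,5-dimethoxy-4-(triisopropylsilyloxy)phenyl]propan-1-one F5.
- Chelation-controlled reduction of F5 with Zn(BH4)2 in Et2O at −30 °C (Cram chelate between the carbonyl and the aryloxy oxygen) should deliver the anti alcohol 9, after which steps 6 and 7 follow unchanged.

Step 5 (hydride displacement). The C7 alkoxide formed by the hydride may close an oxetane or trigger Grob-type fragmentation of the 1,3-hydroxy tosylate, or hydride delivery to the β-branched primary carbon may be slow. The fallback removes the free hydroxyl from play; it sets out from tosylate 8 and returns to the route at target 11.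
- The C7 hydroxyl would be capped with TESOTf and 2,6-lutidine in CH2Cl2 at −78 °C to give (2S,3R)-2-(4-bromo-2,6-dimethoxyphenoxy)-3-[3,5-dimethoxy-4-(triisopropylsilyloxy)phenyl]-3-(triethylsilyloxy)propyl 4-methylbenzenesulfonate F6.
- LiEt3BH in THF would then reduce the tosylate of this alkoxide-free substrate to [(1R,2S)-2-(4-bromo-2,6-dimethoxyphenoxy)-1-[3,5-dimethoxy-4-(triisopropylsilyloxy)phenyl]propoxy]triethylsilane F7.
- Suzuki coupling under the conditions of step 6 would give [(1R,2S)-2-[2,6-dimethoxy-4-[(E)-prop-1-enyl]phenoxy]-1-[3,5-dimethoxy-4-(triisopropylsilyloxy)phenyl]propoxy]triethylsilane F8.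
- One treatment with Bu4NF and AcOH in THF would remove both silyl groups and give 11.

Step 6 (Suzuki coupling). Oxidative addition into the electron-rich aryl bromide may be sluggish, the propenylboron partner may protodeboronate or lose E purity, and the aryl silyl ether may be lost early in hot aqueous base. The fallback is base-free; it sets out from bromide 9 and returns to the route at 10.
- Stille coupling of 9 with allyltributylstannane (Pd(PPh3)4, toluene, 100 °C) should give (1R,2S)-2-(4-allyl-2,6-dimethoxyphenoxy)-1-[3,5-dimethoxy-4-(triisopropylsilyloxy)phenyl]propan-1-ol F9.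
- Migration of the double bond into conjugation with PdCl2(MeCN)2 in CH2Cl2 at rt should then give the thermodynamically preferred E-propenyl compound 10.

**Further compounds**

F1 | step 2 | ethyl (S)-2-(4-bromo-2,6-dimethoxyphenoxy)propanoate | COc1cc(Br)cc(OC)c1O[C@@H](C)C(=O)OCC
F2 | step 2 | (S)-2-(4-bromo-2,6-dimethoxyphenoxy)-N-methoxy-N-methylpropanamide | COc1cc(Br)cc(OC)c1O[C@@H](C)C(=O)N(C)OC
F3 | step 2 | (4-bromo-2,6-dimethoxyphenoxy)triisopropylsilane | COc1cc(Br)cc(OC)c1O[Si](C(C)C)(C(C)C)C(C)C
F4 | step 2 | [3,5-dimethoxy-4-(triisopropylsilyloxy)phenyl]magnesium bromide | COc1cc([Mg]Br)cc(OC)c1O[Si](C(C)C)(C(C)C)C(C)C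
F5 | step 2 | (S)-2-(4-bromo-2,6-dimethoxyphenoxy)-1-[3,5-dimethoxy-4-(triisopropylsilyloxy)phenyl]propan-1-one | COc1cc(Br)cc(OC)c1O[C@@H](C)C(=O)c1cc(OC)c(O[Si](C(C)C)(C(C)C)C(C)C)c(OC)c1
F6 | step 5 | (2S,3R)-2-(4-bromo-2,6-dimethoxyphenoxy)-3-[3,5-dimethoxy-4-(triisopropylsilyloxy)phenyl]-3-(triethylsilyloxy)propyl 4-methylbenzenesulfonate | COc1cc(Br)cc(OC)c1O[C@@H](COS(=O)(=O)c1ccc(C)cc1)[C@H](O[Si](CC)(CC)CC)c1cc(OC)c(O[Si](C(C)C)(C(C)C)C(C)C)c(OC)c1
F7 | step 5 | [(1R,2S)-2-(4-bromo-2,6-dimethoxyphenoxy)-1-[3,5-dimethoxy-4-(triisopropylsilyloxy)phenyl]propoxy]triethylsilane | COc1cc(Br)cc(OC)c1O[C@@H](C)[C@H](O[Si](CC)(CC)CC)c1cc(OC)c(O[Si](C(C)C)(C(C)C)C(C)C)c(OC)c1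
F8 | step 5 | [(1R,2S)-2-[2,6-dimethoxy-4-[(E)-prop-1-enyl]phenoxy]-1-[3,5-dimethoxy-4-(triisopropylsilyloxy)phenyl]propoxy]triethylsilane | C/C=C/c1cc(OC)c(O[C@@H](C)[C@H](O[Si](CC)(CC)CC)c2cc(OC)c(O[Si](C(C)C)(C(C)C)C(C)C)c(OC)c2)c(OC)c1
F9 | step 6 | (1R,2S)-2-(4-allyl-2,6-dimethoxyphenoxy)-1-[3,5-dimethoxy-4-(triisopropylsilyloxy)phenyl]propan-1-ol | C=CCc1cc(OC)c(O[C@@H](C)[C@H](O)c2cc(OC)c(O[Si](C(C)C)(C(C)C)C(C)C)c(OC)c2)c(OC)c1
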